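We start from amounts: each flask receives 0.050 M of starting material, 60.0 mM of partner and 1.95 mM of free catalyst; alpha feeds the partner over 20 s, zeta feeds the starting material over the same time, and delta feeds nothing.

| setting | alpha | zeta | delta |
|---|---|---|---|
| starting material | 0.050 M | 0.050 M (fed, over 20 s) | 0.050 M |
| partner | 1.20 equiv (fed, over 20 s) | 1.20 equiv | 1.20 equiv |
| free catalyst | 3.9 mol% | 3.9 mol% | 3.9 mol% |
| time | 100 s | 100 s | 100 s |
| remark | all else is in the flask from the start; the feed brings no volume worth counting | all else is in the flask from the start; the feed brings no volume worth counting | everything together at the start |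

- which flask leads in share of target in target plus isomer of the product ("all alike" within 1.5 percentage points) (alpha / zeta / delta / all alike)
- share of target in target plus isomer of the product at the end, alpha
- share of target in target plus isomer of the product at the end, zeta
- share of target in target plus isomer of the product at the end, delta

- target is meant together with its crystals
- solid, in amounts per volume of the solution: crystals
- run time (alpha): 100 s

    starting material + free catalyst → catalyst intermediate A (k1 = 51 L mol⁻¹ s⁻¹)
    catalyst intermediate A → catalyst intermediate B (k2 = 2.9 s⁻¹)
    partner + catalyst intermediate B ⇌ catalyst intermediate C (K3 = 53 L mol⁻¹, k3 = 14 L mol⁻¹ s⁻¹)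
    catalyst intermediate C → free catalyst + target (k4 = 9.3 s⁻¹)
    partner → decomposed reagent (k5 = 0.21 s⁻¹)
    target ⇌ isomer of the product (K6 = 0.81, k6 = 0.048 s⁻¹)
    crystals ⇌ target, rate k7*(cs7 - [target]) while solid is left; crystals form when [target] > cs7 (cs7 = 2.9 mM, k7 = 2.1 s⁻¹)

The half-lives climb a ladder. Catalyst intermediate A turns into catalyst intermediate B in 0.239 s, crystals close a gap to the solubility in 0.330 s, the partner decomposes in 3.30 s, and target and isomer of the product relax towards each other in 6.46 s. That relaxation is short against the run of 100 s, so we read the end as a balance, not a race.

While solid is left, dissolved target stands at the solubility c_s, 2.9 mM, and the isomer at K c_s, with K = 0.81. Let T be target, crystals included, plus isomer. The crystal threshold T*, the sum of c_s and K c_s, is the total that saturated solution and its isomer just hold without solid: 5.25 mM. Below T* the share of target is the plain balance, 55.2%; above it the isomer is capped, and the share is one minus K c_s/T.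

Can a flask reach T*? It takes 2.69 turnovers of the catalyst. Per catalyst, capture of catalyst intermediate B by the partner runs at most at k_c[partner], with k_c = 14 L mol⁻¹ s⁻¹, and with decomposition at k_d = 0.21 s⁻¹ the time integral of the partner stays at or below its charge over k_d. That gives a ceiling of 4.00 turnovers and, at that ceiling, a share of 69.9%.

Time on the other legs of the cycle is lost from this ceiling. In alpha, catalyst stands ready as partner trickles in. In zeta, the feed outlasts the partner's half-life, so starting material arrives while the partner burns. We commit to alpha above T* and leading, to zeta below T*, and we leave delta open.

The forecast gives alpha 62%, zeta 55.2% and delta 55.5%, with alpha leading, holding that “product above about 5.25 mM (2.9 mM dissolved target plus 2.35 mM isomer) stays protected as crystals”, and so it differs from us in naming a value for delta, which we left open.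

The simulation gives 61.4% for alpha, 55.3% for zeta and 55.3% for delta, so alpha leads.

At 100 s, alpha holds T = 6.06 mM, above T*, and the rule gives it 61.2%. Delta at 100 s holds 4.71 mM, below T*, with crystals at 0%. The neighbour is delta read at 25 s. Its total, 4.69 mM, is also below T*, so the threshold allows it no lasting solid and points to 55.2%. Yet that reading of delta still shows crystals at 0.191% of the starting material charged and a share of target of 63.6%.

The numbers belong to no real substance, and the outcome is calculated.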